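**Retrosynthetic overview**

1. Target ⇒ (acetylation, SN2 demethylation of the C-19 ester, Takai–Lombardo methylenation at C-8, enolate hydroxylation at C-7) ⇒ methyl 8-oxo-17-norlabda-12E,14-dien-19-oate; its whole side chain comes from C-9 alkylation of a regiodefined C-8/C-9 silyl enol ether with (3E)-5-bromo-3-methylpenta-1,3-diene.
2. C-18 and H-5 ⇒ reductive methylation of a C-4=C-5 unsaturated ester; C-20 ⇒ copper-catalysed asymmetric 1,4-methylation at C-10, the only catalyst-set stereocentre (C-5, C-4, C-9 and C-7 are relayed from it by substrate control).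
3. Key disconnection (ring A): C-1–C-2 and C-4–C-5 by a doubly vinylogous [3+3] Michael/aldol annulation of 3-methylcyclohex-2-en-1-one (ring B plus C-1) with methyl 2-oxobut-3-enoate (C-2, C-3, C-4, C-19), giving a flat, achiral bicyclic dienone ester.
4. Enabling feature: C-8 of ring B (the exocyclic methylene carbon) is a latent ketone and C-10 is its β-carbon, so C-1 and C-5, the two ring-A atoms bound to C-10, are both γ-positions of the enone C-8(=O)–C-9=C-10; C-4 carries the carboxyl carbon C-19 and can therefore be the keto carbon of a vinyl α-keto ester.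
5. Ring order: ring B is bought as the cyclohexenone, ring A is closed in the key step, no further ring is formed.

Key step: step 2

Remark: atom numbers are labdane numbers (C-1 to C-20) and α/β refer to the usual drawing with the C-10 methyl group β; methyl 2-hydroxybut-3-enoate, 3-methylcyclohex-2-en-1-one and (2E)-3-methylpent-2-en-4-yn-1-ol are taken as commercial, and the ligand enantiomer in step 3 is taken to be the one that gives the configuration drawn.

**Route**

Step 1
Reactants: 1 methyl 2-hydroxybut-3-enoate
Product: 2 methyl 2-oxobut-3-enoate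
Conditions: Dess–Martin periodinane, NaHCO3, CH2Cl2, 0 °C → rt; cold filtered solution used at once
Reagents that add atoms: none
Why: Dess–Martin oxidation of the secondary allylic α-hydroxy ester gives the vinyl α-keto ester under neutral conditions, and immediate use avoids its hetero-Diels–Alder dimerisation.

Step 2
Reactants: 2 methyl 2-oxobut-3-enoate; 3 3-methylcyclohex-2-en-1-one
Product: 6 methyl 6-oxo-2,3,4,6,7,8-hexahydronaphthalene-1-carboxylate, via keto ester 4 (not isolated), via aldol 5 (not isolated)
Conditions: 3 (2 equiv), 9-amino-9-deoxy-epi-quinine (20 mol%), 2-fluorobenzoic acid (40 mol%), toluene, 40 °C, 2 added over 6 h; then 60 °C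
Reagents that add atoms: none
Why: Proposed new method: the primary amine converts 3 into its exocyclic linear dienamine, whose γ-carbon (C-1, the former methyl group) adds to the unhindered CH2 terminus (C-2) of 2 in a vinylogous Michael addition to give 4, the dienamine is then re-formed on the ring side and its γ-carbon C-5 attacks the strongly electrophilic α-keto carbonyl C-4 in an intramolecular vinylogous aldol addition (5), and water is lost through the dienamine (vinylogous E1cB) to leave the fully conjugated dienone ester 6. The closest known reaction types are the primary-amine-catalysed vinylogous Michael and vinylogous aldol reactions of 3-methylcyclohex-2-en-1-one at its γ-methyl group (the aldol with α-keto esters) and the Robinson annulation, of which this is the doubly vinylogous [3+3] counterpart. Ring A is closed by a 6-(enolendo)-exo-trig aldol step. The two stereocentres that appear in 5 (C-4 and C-5) are erased by the dehydration, so 6 is achiral and the step has no stereochemical task. The step needs γ- over α-attack of the dienamine and reaction of the exocyclic γ-carbon first: both are the known preferences of β-methylcyclohexenone dienamines, and the later events are under thermodynamic control because 1,2-adducts at the keto group and aldol adducts through C-9 are reversible while only closure through C-5 can lose water to the conjugated dienone.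

Step 3
Reactants: 6 methyl 6-oxo-2,3,4,6,7,8-hexahydronaphthalene-1-carboxylate
Product: 8 methyl (4aR)-6-[(tert-butyldimethylsilyl)oxy]-4a-methyl-2,3,4,4a,7,8-hexahydronaphthalene-1-carboxylate, via aluminium enolate 7 (not isolated)
Conditions: AlMe3, copper thiophene-2-carboxylate C5H3CuO2S (5 mol%), (R,S,S)-binaphthol N,N-bis(1-phenylethyl)phosphoramidite (10 mol%), Et2O, −30 °C; then t-BuMe2SiOTf, THF, −30 → 0 °C
Reagents that add atoms: trimethylaluminium C[Al](C)C; tert-butyldimethylsilyl trifluoromethanesulfonate CC(C)(C)[Si](C)(C)OS(=O)(=O)C(F)(F)F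
Why: Copper-catalysed asymmetric conjugate addition of AlMe3, which on cyclic dienones prefers 1,4- over 1,6-addition, creates the quaternary C-10 centre on the flat achiral substrate under pure catalyst control (ligand decides the face), and O-silylation of the aluminium enolate stores the C-8/C-9 enolate regiochemistry.

Step 4
Reactants: 8 methyl (4aR)-6-[(tert-butyldimethylsilyl)oxy]-4a-methyl-2,3,4,4a,7,8-hexahydronaphthalene-1-carboxylate
Product: 10 methyl (1S,4aS,8aR)-6-[(tert-butyldimethylsilyl)oxy]-1,4a-dimethyl-1,2,3,4,4a,7,8,8a-octahydronaphthalene-1-carboxylate, via lithium enolate 9 (not isolated)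
Conditions: Li, NH3(l)/THF, t-BuOH (1 equiv), −78 °C; isoprene; then MeI, −78 → −33 °C
Reagents that add atoms: iodomethane CI
Why: Birch-type reductive alkylation of the α,β-unsaturated ester: the β-carbanion at C-5 is protonated from the α face (trans ring fusion, anti to the C-10 methyl group) and MeI then enters C-4 of enolate 9 from the equatorial α side because the axial β side is blocked by the 1,3-diaxial C-10 methyl group, which leaves the ester axial (C-19) while the silyl enol ether stays inert.

Step 5
Reactants: 11 (2E)-3-methylpent-2-en-4-yn-1-ol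
Product: 12 (2E)-3-methylpenta-2,4-dien-1-ol
Conditions: H2 (1 atm), Pd on CaCO3 poisoned with Pb(OAc)2 (Lindlar catalyst), quinoline, EtOAc, 0 °C
Reagents that add atoms: none
Why: Lindlar semihydrogenation stops at the terminal alkene and does not touch the E-trisubstituted double bond.

Step 6
Reactants: 12 (2E)-3-methylpenta-2,4-dien-1-ol
Product: 13 (3E)-5-bromo-3-methylpenta-1,3-diene
Conditions: PBr3, Et2O, −10 °C, dark; used crude
Reagents that add atoms: phosphorus tribromide BrP(Br)Br
Why: Bromination of the primary allylic alcohol through its phosphite ester at low temperature keeps the E geometry and gives the primary dienyl bromide, the more stable allylic isomer.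

Step 7
Reactants: 10 methyl (1S,4aS,8aR)-6-[(tert-butyldimethylsilyl)oxy]-1,4a-dimethyl-1,2,3,4,4a,7,8,8a-octahydronaphthalene-1-carboxylate; 13 (3E)-5-bromo-3-methylpenta-1,3-diene
Product: 16 methyl 8-oxo-17-norlabda-12E,14-dien-19-oate, via sulfonium enolate 14 (not isolated), via 9-epi ketone 15 (not isolated)
Conditions: tris(dimethylamino)sulfonium difluorotrimethylsilicate, THF, −78 °C; 13, −78 → 0 °C; then NaOMe (cat.), MeOH, rt
Reagents that add atoms: none
Why: Fluoride cleavage of the silyl enol ether gives the regiodefined naked enolate 14, which is C-alkylated (SN2) by the primary allylic bromide mainly anti to the C-10 methyl group (15), and base equilibration through the enolate then places the side chain in the equatorial 9β position (9α-H), the thermodynamic arrangement of 9-substituted 8-oxo decalins of this type.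

Step 8
Reactants: 16 methyl 8-oxo-17-norlabda-12E,14-dien-19-oate
Product: 18 methyl 7α-hydroxy-8-oxo-17-norlabda-12E,14-dien-19-oate, via potassium enolate 17 (not isolated)
Conditions: KN(SiMe3)2, THF, −78 °C; 2-(benzenesulfonyl)-3-phenyloxaziridine, −78 °C; NH4Cl (aq)
Reagents that add atoms: 2-(benzenesulfonyl)-3-phenyloxaziridine O=S(=O)(c1ccccc1)N1OC1c1ccccc1
Why: Kinetic deprotonation takes the unhindered C-7 proton (C-9 is tertiary and next to the quaternary C-10), and Davis enolate hydroxylation delivers oxygen along the axial α trajectory of the chair-like enolate to give the axial 7α-alcohol.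

Step 9
Reactants: 18 methyl 7α-hydroxy-8-oxo-17-norlabda-12E,14-dien-19-oate
Product: 19 methyl 7α-hydroxylabda-8(17),12E,14-trien-19-oate
Conditions: Zn, CH2Br2, TiCl4, THF (reagent preformed at 0–5 °C); 18, CH2Cl2, 0 °C → rt
Reagents that add atoms: dibromomethane BrCBr
Why: Takai–Lombardo methylenation converts the hindered, enolisable α-hydroxy ketone into the exocyclic alkene under non-basic conditions, so neither C-7 nor C-9 should epimerise and the free hydroxyl group, the ester and the diene are tolerated.

Step 10
Reactants: 19 methyl 7α-hydroxylabda-8(17),12E,14-trien-19-oate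
Product: 20 7α-hydroxylabda-8(17),12E,14-trien-19-oic acid
Conditions: n-PrSLi (from n-PrSH and n-BuLi), HMPA, rt; then dilute HCl to pH 3
Reagents that add atoms: none
Why: The axial neopentyl-type C-19 methyl ester resists saponification but is cleaved by SN2 attack of the thiolate on the O-methyl carbon, which is insensitive to hindrance at the carbonyl group and leaves the alkenes and the allylic alcohol alone.

Step 11
Reactants: 20 7α-hydroxylabda-8(17),12E,14-trien-19-oic acid
Product: 22 7α-acetoxylabda-8(17),12E,14-trien-19-oic acid, via mixed anhydride 21 (not isolated)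
Conditions: Ac2O, pyridine, DMAP (cat.), CH2Cl2, 0 °C → rt; then NaHCO3 (aq)/THF, rt; acidify to pH 4
Reagents that add atoms: acetic anhydride CC(=O)OC(C)=O
Why: DMAP-catalysed acetylation of the axial allylic alcohol proceeds with retention at C-7, and the carboxyl group, acetylated in passing to mixed anhydride 21, is set free again in the bicarbonate work-up because water attacks the unhindered acetyl carbonyl.

**Compound list**

1 | methyl 2-hydroxybut-3-enoate (racemic) | C=CC(O)C(=O)OC | starting material
2 | methyl 2-oxobut-3-enoate | C=CC(=O)C(=O)OC | intermediate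
3 | 3-methylcyclohex-2-en-1-one | CC1=CC(=O)CCC1 | starting material
4 | methyl 2-oxo-5-(3-oxocyclohex-1-en-1-yl)pentanoate (Michael adduct, not isolated) | O=C1C=C(CCCC(=O)C(=O)OC)CCC1 | intermediate
5 | methyl 1-hydroxy-6-oxo-1,2,3,4,6,7,8,8a-octahydronaphthalene-1-carboxylate (aldol adduct, diastereomer mixture, not isolated) | O=C1C=C2CCCC(O)(C(=O)OC)C2CC1 | intermediate
6 | methyl 6-oxo-2,3,4,6,7,8-hexahydronaphthalene-1-carboxylate (achiral; C-8 ketone, C-9=C-10 and C-4=C-5) | O=C1C=C2CCCC(C(=O)OC)=C2CC1 | intermediate
7 | dimethylaluminium enolate (O–Al at C-8, C-8=C-9) of the 10β-methyl ketone, not isolated | C1=C(O[Al](C)C)CCC2[C@]1(C)CCCC=2C(=O)OC | intermediate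
8 | methyl (4aR)-6-[(tert-butyldimethylsilyl)oxy]-4a-methyl-2,3,4,4a,7,8-hexahydronaphthalene-1-carboxylate (10β-methyl) | C1=C(O[Si](C)(C)C(C)(C)C)CCC2[C@]1(C)CCCC=2C(=O)OC | intermediate
9 | lithium ester enolate at C-4/C-19 with 5α-H (trans-fused), not isolated | C1=C(O[Si](C)(C)C(C)(C)C)CC[C@@H]2[C@]1(C)CCCC2=C([O-])OC.[Li+] | intermediate
10 | methyl (1S,4aS,8aR)-6-[(tert-butyldimethylsilyl)oxy]-1,4a-dimethyl-1,2,3,4,4a,7,8,8a-octahydronaphthalene-1-carboxylate (trans fusion, 5α-H, 10β-CH3, ester β-axial, 4α-CH3) | C1=C(O[Si](C)(C)C(C)(C)C)CC[C@@H]2[C@]1(C)CCC[C@]2(C)C(=O)OC | intermediate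
11 | (2E)-3-methylpent-2-en-4-yn-1-ol | C#C/C(C)=C/CO | starting material
12 | (2E)-3-methylpenta-2,4-dien-1-ol | C=C/C(C)=C/CO | intermediate
13 | (3E)-5-bromo-3-methylpenta-1,3-diene | C=C/C(C)=C/CBr | intermediate
14 | tris(dimethylamino)sulfonium C-8/C-9 enolate of the 8-oxo ester, not isolated | C1=C([O-])CC[C@@H]2[C@]1(C)CCC[C@]2(C)C(=O)OC.CN(C)[S+](N(C)C)N(C)C | intermediate
15 | methyl 8-oxo-17-nor-9-epi-labda-12E,14-dien-19-oate (9β-H, side chain α-axial), not isolated | C=C/C(C)=C/C[C@@H]1C(=O)CC[C@@H]2[C@]1(C)CCC[C@]2(C)C(=O)OC | intermediate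
16 | methyl 8-oxo-17-norlabda-12E,14-dien-19-oate (5α-H, 9α-H, 10β-CH3) | C=C/C(C)=C/C[C@H]1C(=O)CC[C@@H]2[C@]1(C)CCC[C@]2(C)C(=O)OC | intermediate
17 | potassium C-7/C-8 enolate of 16, not isolated | C=C/C(C)=C/C[C@H]1C([O-])=CC[C@@H]2[C@]1(C)CCC[C@]2(C)C(=O)OC.[K+] | intermediate
18 | methyl 7α-hydroxy-8-oxo-17-norlabda-12E,14-dien-19-oate | C=C/C(C)=C/C[C@H]1C(=O)[C@H](O)C[C@@H]2[C@]1(C)CCC[C@]2(C)C(=O)OC | intermediate
19 | methyl 7α-hydroxylabda-8(17),12E,14-trien-19-oate | C=C/C(C)=C/C[C@H]1C(=C)[C@H](O)C[C@@H]2[C@]1(C)CCC[C@]2(C)C(=O)OC | intermediate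
20 | 7α-hydroxylabda-8(17),12E,14-trien-19-oic acid | C=C/C(C)=C/C[C@H]1C(=C)[C@H](O)C[C@@H]2[C@]1(C)CCC[C@]2(C)C(=O)O | intermediate
21 | acetic 7α-acetoxylabda-8(17),12E,14-trien-19-oic anhydride, not isolated | C=C/C(C)=C/C[C@H]1C(=C)[C@H](OC(C)=O)C[C@@H]2[C@]1(C)CCC[C@]2(C)C(=O)OC(C)=O | intermediate
22 | 7α-acetoxylabda-8(17),12E,14-trien-19-oic acid | C=C/C(C)=C/C[C@H]1C(=C)[C@H](OC(C)=O)C[C@@H]2[C@]1(C)CCC[C@]2(C)C(=O)O | target

**Step count and risks**

Total step count: 11. Longest linear sequence: 9 steps (steps 1–4 and 7–11); steps 5 and 6 make the side-chain bromide.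

Steps most likely to fail:

Step 2 (proposed new method). The dienamine may react through its α- or α′-carbon instead of the γ-carbons, the vinyl keto ester may oligomerise before it is captured, and the dienone may tautomerise to the aromatic hydroxytetralin ester. The fallback is a stepwise, classical assembly of the same ring. It does not consume a numbered compound: commercial 3-ethoxycyclohex-2-en-1-one takes the place of 3, and the sequence comes back at 4 (isolated this time) and then 6. Stork–Danheiser addition of ClMg(CH2)3OMgCl followed by aqueous HCl should give 3-(3-hydroxypropyl)cyclohex-2-en-1-one F1. Appel iodination (I2, PPh3, imidazole) gives 3-(3-iodopropyl)cyclohex-2-en-1-one F2. Alkylation of the sodium salt of methyl 1,3-dithiane-2-carboxylate (NaH, DMF) gives methyl 2-[3-(3-oxocyclohex-1-en-1-yl)propyl]-1,3-dithiane-2-carboxylate F3. Dithiane removal (NBS, aqueous acetone) releases keto ester 4, which is closed to 6 by an ordinary amine-mediated intramolecular aldol condensation at the γ-position (pyrrolidine, AcOH, toluene, 60 °C).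

Step 3. Facial discrimination by the chiral copper complex may be weak on this fused, flat dienone, and 1,6-addition or uncatalysed 1,2-addition may compete. The fallback replaces catalyst control by resolution; it sets out from 6 and comes back at 10. Ligand-free conjugate methylation (AlMe3, CuBr·SMe2, Et2O, then t-BuMe2SiOTf) should give racemic material, that is 8 together with its mirror image ent-8 F4. This is carried through step 4 to the racemate of 10 (10 together with ent-10 F5). Separation of the enantiomers by preparative chromatography on a chiral stationary phase delivers 10.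

Step 7. Proton transfer between the naked enolate and the product may erode regiocontrol or cause dialkylation, the dienyl bromide may ionise or isomerise, and equilibration at C-9 may stay incomplete. The fallback builds the diene stepwise from a robust electrophile; it sets out from 10 and comes back at 16. Enolate alkylation with allyl bromide under the conditions of step 7 (including the NaOMe equilibration) should give methyl 8-oxo-17-nor-13,14,15,16-tetranorlabd-12-en-19-oate F6, the 9β-allyl ketone. Oxidative cleavage (OsO4 cat., NaIO4, 2,6-lutidine, dioxane/H2O) gives the C-12 aldehyde F7. Wittig reaction with Ph3P=C(CH3)CHO (toluene, 80 °C) gives the (E)-enal F8. Methylenation of the aldehyde with Ph3P=CH2 (THF, −78 → 0 °C), which leaves the hindered C-8 ketone alone, gives 16.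

Further compounds
F1 | step 2 | 3-(3-hydroxypropyl)cyclohex-2-en-1-one | O=C1C=C(CCCO)CCC1
F2 | step 2 | 3-(3-iodopropyl)cyclohex-2-en-1-one | O=C1C=C(CCCI)CCC1
F3 | step 2 | methyl 2-[3-(3-oxocyclohex-1-en-1-yl)propyl]-1,3-dithiane-2-carboxylate | O=C1C=C(CCCC2(C(=O)OC)SCCCS2)CCC1
F4 | step 3 | ent-8, methyl (4aS)-6-[(tert-butyldimethylsilyl)oxy]-4a-methyl-2,3,4,4a,7,8-hexahydronaphthalene-1-carboxylate | C1=C(O[Si](C)(C)C(C)(C)C)CCC2[C@@]1(C)CCCC=2C(=O)OC
F5 | step 3 | ent-10, methyl (1R,4aR,8aS)-6-[(tert-butyldimethylsilyl)oxy]-1,4a-dimethyl-1,2,3,4,4a,7,8,8a-octahydronaphthalene-1-carboxylate | C1=C(O[Si](C)(C)C(C)(C)C)CC[C@H]2[C@@]1(C)CCC[C@@]2(C)C(=O)OC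
F6 | step 7 | 9β-allyl ketone, methyl 8-oxo-17-nor-13,14,15,16-tetranorlabd-12-en-19-oate | C=CC[C@H]1C(=O)CC[C@@H]2[C@]1(C)CCC[C@]2(C)C(=O)OC
F7 | step 7 | C-12 aldehyde, methyl 8,12-dioxo-13,14,15,16,17-pentanorlabdan-19-oate | O=CC[C@H]1C(=O)CC[C@@H]2[C@]1(C)CCC[C@]2(C)C(=O)OC
F8 | step 7 | (E)-enal, methyl 8,14-dioxo-15,17-dinorlabd-12E-en-19-oate | O=C/C(C)=C/C[C@H]1C(=O)CC[C@@H]2[C@]1(C)CCC[C@]2(C)C(=O)OC
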